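**Plan**

1. Retrosynthesis: acetate removal and C6=C7 dehydrogenation are undone first. Both C16–C17 bonds (ring D of the upper half, ring D′ of the lower half) are then cut, giving a bis-seco dimer with a 2-iodoethyl arm on C14 and a C17(Me)=C22 alkene in ring E. The 1,4-dioxane is cut by retro-[4+2] into an o-quinone and a styrene, both from one seco-D monomer.
2. The monomer is cut at C20–CH3, at C19=C20 and C22=C17 (Wittig, metathesis), at C13–C18 (Ireland–Claisen), at C14–C15 (reductive alkylation) and in ring C (Robinson annulation), back to 6,7-dimethoxy-2-tetralone.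
3. Forward ring order: A/B (tetralone) → C → E → dioxane → D and D′ together, last.
4. Enabling feature: the vicinal quaternary pair C13/C14 holds C16 (on C14) next to C17, which lies two bonds from C13 through C18. The trisubstituted ring E alkene C17=C22 gives the tertiary C17 radical on Markovnikov hydrogen-atom transfer.
5. Stereochemistry: C9 from a chiral-imine Michael addition; C8 and C14 from reductive alkylation; C13 and C18 from the Ireland–Claisen step (chirality transfer from C11–O); C20 from enolate methylation; C17 from cis ring fusion in the key step; C6′/C7′ from α-face cycloaddition.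

Key step: step 25

Remark on the chemistry: atoms are numbered as in the 24-nor-friedelane (celastroid) skeleton, with primes for the lower half that carries the free catechol; α is the face of H-8, β the face of the C9 methyl. Lithium species are drawn covalently.

**Route**

Step 1
Reactants: 1 6,7-dimethoxy-2-tetralone
Product: 4 rac-6,7-dimethoxy-1-methyl-2-tetralone, via enamine 2 (not isolated), via iminium iodide 3 (not isolated)
Conditions: pyrrolidine, PhH, reflux (−H2O); MeI, dioxane, reflux; H2O, 25 °C
Reagents that add atoms: iodomethane, CI; water, O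
Why: Stork enamine alkylation, in which the arene-conjugated enamine of a 2-tetralone is C-methylated at the benzylic carbon (future C9) and hydrolysed back to the ketone; the stereocenter is reset in step 2.

Step 2
Reactants: 4 rac-6,7-dimethoxy-1-methyl-2-tetralone; 5 pent-1-en-3-one
Product: 8 (S)-6,7-dimethoxy-1-methyl-1-(3-oxopentyl)-2-tetralone, via chiral enamine 6 (not isolated), via adduct imine 7 (not isolated)
Conditions: (S)-1-phenylethylamine, TsOH (cat.), toluene, reflux (−H2O); 5, THF, 25 °C; AcOH/H2O, 25 °C
Reagents that add atoms: water, O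
Why: Michael addition of the secondary enamine tautomer of the chiral imine at the more substituted α-carbon, on the face anti to the phenyl group of the auxiliary, should set quaternary C9 as S (9β-methyl), by analogy with the 2-methylcyclohexanone series.

Step 3
Reactants: 8 (S)-diketone
Product: 9 tricyclic enone (C13 ketone; C8=C14; 9β-methyl; 2,3-dimethoxy ring A)
Conditions: NaOMe, MeOH, 60 °C
Reagents that add atoms: none
Why: Intramolecular aldol condensation (second half of a Robinson annulation) should close ring C as the tetrasubstituted enone without touching C9.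

Step 4
Reactants: 9 tricyclic enone
Product: 10 4-bromo enone
Conditions: NBS, MeCN, 0 °C
Reagents that add atoms: N-bromosuccinimide, BrN1C(=O)CCC1=O
Why: Electrophilic aromatic bromination ortho to a methoxy group should go to C4, because the other free position (C1) is shielded by quaternary C9.

Step 5
Reactants: 10 4-bromo enone
Product: 11 4-methyl enone
Conditions: MeB(OH)2, Pd(dppf)Cl2 (cat.), K2CO3, dioxane/H2O, 90 °C
Reagents that add atoms: methylboronic acid, CB(O)O
Why: Suzuki–Miyaura methylation of the aryl bromide installs the ring A methyl (C23).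

Step 6
Reactants: 11 4-methyl enone
Product: 13 14α-(2-chloroethyl) ketone (C13=O; 8α-H; 9β-methyl; 14β-methyl), via lithium enolate 12 (not isolated)
Conditions: Li (2.2 equiv), NH3/THF, −78 °C; NH3 evaporated; BrCH2CH2Cl, THF/HMPA, −78 → 0 °C
Reagents that add atoms: 1-bromo-2-chloroethane, ClCCBr
Why: Dissolving-metal reductive alkylation, in which C8 is protonated on the α face (trans B/C fusion) and the regiodefined C13–C14 enolate is alkylated anti to the axial 9β-methyl, so C15 should enter α and leave the C14 methyl β.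

Step 7
Reactants: 13 14α-(2-chloroethyl) ketone
Product: 14 Δ11-13-ketone (enone)
Conditions: Pd(O2CCF3)2 (cat.), DMSO (cat.), O2 (1 atm), AcOH, 80 °C
Reagents that add atoms: none
Why: Palladium-catalysed aerobic α,β-dehydrogenation of a cyclohexanone; only C12 carries α-hydrogens (C14 is quaternary), so only the C11=C12 enone can form.

Step 8
Reactants: 14 Δ11-13-ketone
Product: 15 13β-hydroxy-13α-methyl-Δ11 tertiary allylic alcohol
Conditions: MeLi, CeCl3, THF, −78 °C; AcOH quench at −78 °C
Reagents that add atoms: methyllithium, [Li]C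
Why: Organocerium 1,2-addition to the hindered enone should occur from the α face, anti to the adjacent axial 14β-methyl; the cold quench keeps the tertiary alkoxide from displacing the C16 chloride.

Step 9
Reactants: 15 tertiary allylic alcohol
Product: 16 11β-hydroxy-Δ12 allylic alcohol (13-methyl on the alkene)
Conditions: Re2O7 (cat.), Et2O, 0 °C
Reagents that add atoms: none
Why: Rhenium-oxo-catalysed 1,3-transposition of an allylic alcohol ([3,3] shift of the perrhenate ester) should move the oxygen suprafacially from C13β to C11β, driven by the more substituted C12=C13 alkene and the less hindered secondary alcohol.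

Step 10
Reactants: 16 11β-hydroxy-Δ12 allylic alcohol
Product: 17 11β-(3-methylbut-2-enoate) ester
Conditions: 3-methylbut-2-enoyl chloride, pyridine, DMAP (cat.), CH2Cl2, 0 → 25 °C
Reagents that add atoms: 3-methylbut-2-enoyl chloride, CC(C)=CC(=O)Cl
Why: Acylation of the secondary allylic alcohol places the future C19–C18–C17(Me) unit on the 11β-oxygen.

Step 11
Reactants: 17 11β-(3-methylbut-2-enoate) ester
Product: 20 acid with 13β-[CH(CO2H)(isopropenyl)] and 13α-methyl (C11=C12), via silyl dienol ether 18 (not isolated), via silyl ester 19 (not isolated)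
Conditions: LiN(i-Pr)2, THF/HMPA, −78 °C; Me3SiCl; −78 → 50 °C; 1 M HCl
Reagents that add atoms: none
Why: Ireland–Claisen rearrangement of the γ-deprotonated ester forms the hindered C13–C18 bond suprafacially from the 11β-oxygen (C18 on the β face, 13α-methyl); the s-cis ester should give the silyl ketene acetal with isopropenyl cis to OSiMe3, and the boat transition state that turns this group away from the 14β-methyl should set C18 as in the target.

Step 12
Reactants: 20 acid
Product: 21 primary alcohol (C19H2OH)
Conditions: LiAlH4, THF, 0 °C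
Reagents that add atoms: none
Why: Hydride reduction of the carboxylic acid at 0 °C should leave the primary chloride and the alkenes untouched.

Step 13
Reactants: 21 primary alcohol
Product: 22 aldehyde (C19HO)
Conditions: Dess–Martin periodinane, CH2Cl2, 0 °C
Reagents that add atoms: none
Why: Neutral hypervalent-iodine oxidation is chosen so that the α-stereocenter C18 of the β,γ-unsaturated aldehyde is not epimerised or conjugated.

Step 14
Reactants: 23 methyl (triphenylphosphoranylidene)acetate
Product: 25 methyl 2-(triphenylphosphoranylidene)pent-4-enoate, via phosphonium bromide 24 (not isolated)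
Conditions: allyl bromide, EtOAc, 70 °C; NaOH, H2O/CH2Cl2, 0 °C
Reagents that add atoms: allyl bromide, C=CCBr
Why: C-alkylation of a stabilised ylide followed by deprotonation gives the α-allyl ylide that carries C20, C21, C22 and the ester carbon.

Step 15
Reactants: 22 aldehyde; 25 methyl 2-(triphenylphosphoranylidene)pent-4-enoate
Product: 26 (E)-α-allyl enoate (C19=C20)
Conditions: toluene, 90 °C
Reagents that add atoms: none
Why: Wittig olefination with a stabilised ylide is base-free (sparing C18) and should give the E-enoate, in which C18 and the allyl group are cis as ring closure requires.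

Step 16
Reactants: 26 (E)-α-allyl enoate
Product: 27 ring E cyclohexa-1,4-diene ester (C19=C20 and C17=C22)
Conditions: second-generation Grubbs catalyst, CH2Cl2, 40 °C
Reagents that add atoms: none
Why: Ring-closing metathesis between the allyl terminus and the isopropenyl group closes ring E as the trisubstituted C17(Me)=C22 alkene with loss of ethene; the enoate and the ring C alkene are poor metathesis partners.

Step 17
Reactants: 27 ring E cyclohexa-1,4-diene ester
Product: 29 20β-methyl-20α-methoxycarbonyl ring E compound, via ester enolate 28 (not isolated)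
Conditions: LiBH(s-Bu)3, THF, −78 °C; MeI, HMPA, −78 → 0 °C
Reagents that add atoms: iodomethane, CI
Why: Conjugate hydride addition to the enoate gives the ester enolate; MeI should alkylate it anti to the C18 substituent, which is pseudoaxial because of allylic 1,2-strain with the C17 methyl, so the new methyl is β and the ester α.

Step 18
Reactants: 29 20β-methyl ring E compound
Product: 30 11,12-dihydro compound
Conditions: TsNHNH2, NaOAc, THF/H2O, 70 °C
Reagents that add atoms: none
Why: Diimide reduces the cis-disubstituted C11=C12 alkene much faster than the trisubstituted C17=C22 alkene, which is needed for the key step.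

Step 19
Reactants: 30 11,12-dihydro chloride
Product: 31 seco-D monomer iodide (14α-CH2CH2I; ring E C17=C22; 2,3-dimethoxy)
Conditions: NaI, butan-2-one, 80 °C
Reagents that add atoms: sodium iodide, [Na+].[I-]
Why: Finkelstein exchange turns the robust chloride into the iodide needed for nickel activation.

Step 20
Reactants: 31 seco-D monomer iodide
Product: 32 seco-D catechol
Conditions: BBr3, CH2Cl2, −78 → 0 °C; H2O
Reagents that add atoms: none
Why: Boron tribromide cleaves the two aryl methyl ethers; the hindered quaternary methyl ester and the trisubstituted alkene should survive at low temperature.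

Step 21
Reactants: 31 seco-D monomer iodide
Product: 33 Δ6 styrene dimethyl ether
Conditions: DDQ, dioxane, 25 °C
Reagents that add atoms: none
Why: Quinone dehydrogenation by hydride abstraction from benzylic C6 (para to the C2 oxygen) and loss of H-7 should give the C6=C7 styrene; quaternary C9 prevents aromatisation of ring B.

Step 22
Reactants: 33 Δ6 styrene dimethyl ether
Product: 34 Δ6 vinylcatechol
Conditions: BBr3, CH2Cl2, −78 → −20 °C; H2O
Reagents that add atoms: none
Why: Low-temperature demethylation, as used for methoxy-substituted 1,2-dihydronaphthalenes, should free the catechol without ionising the styrene.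

Step 23
Reactants: 34 Δ6 vinylcatechol
Product: 35 Δ6 vinylcatechol diacetate
Conditions: Ac2O, pyridine, 0 °C
Reagents that add atoms: acetic anhydride, CC(=O)OC(C)=O
Why: Acetylation blocks redox exchange with the o-quinone in step 24 and deactivates ring A′ towards DDQ in step 26.

Step 24
Reactants: 32 seco-D catechol; 35 Δ6 vinylcatechol diacetate
Product: 37 bis-seco dimer (cis-fused 1,4-dioxane: O3–C7′ and O2–C6′), via o-quinone 36 (not isolated)
Conditions: Ag2O, MgSO4, Et2O, 0 °C; filtered; 35, CH2Cl2, 25 °C, dark
Reagents that add atoms: none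
Why: Inverse-electron-demand hetero-Diels–Alder reaction of the o-quinone (O=C2–C3=O) with the electron-rich C6′=C7′ styrene, suprafacial on the α face of ring B′ (anti to the 9′β-methyl), should give the cis-dioxane with the connectivity of the natural dimers.

Step 25
Reactants: 37 bis-seco dimer
Product: 38 bis-cyclised dimer diacetate (rings D and D′ closed; C6–C7 saturated in the upper half)
Conditions: Mn(dpm)3 (cat.), Ni(acac)2 (cat.), PhSiH3 (slow addition), K2CO3, (CF3)2CHOH, 1,2-dichloroethane/propylene carbonate, 25 °C, high dilution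
Reagents that add atoms: none
Why: Proposed new method: Mn(dpm)3/PhSiH3 should form a manganese hydride that transfers a hydrogen atom to C22 (and C22′) of each trisubstituted C17=C22 alkene (Markovnikov) to give the tertiary C17 radical, while low-valent nickel activates the primary C16–I bond to an alkylnickel species that captures this radical, and reductive elimination from the resulting trivalent nickel dialkyl forges C16–C17; the closest known reaction type is the intermolecular manganese/nickel dual-catalytic branch-selective hydroalkylation of unactivated olefins with primary alkyl iodides, used here intramolecularly and twice in one molecule. Each ring (D and D′) closes in a 6-exo sense with respect to the C17 radical (atoms C13–C14–C15–C16–C17–C18, new bond exocyclic to ring E), with C16 held over C17 by the vicinal quaternary pair C13/C14. The new quaternary stereocenters C17 and C17′ are controlled by C18 and C18′: the tether leaves C18 on the α face of ring E and can only reach the same face of the planar radical, so the D/E fusion must be cis (17β-methyl), and no other stereocenter is touched. The step needs C–C capture to win over simple reduction of the radical or of the iodide, which proximity and slow silane addition should secure; the only alkenes present are the two that react, since the styrene of the lower half was consumed in step 24 and that of the upper half is not yet present.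

Step 26
Reactants: 38 bis-cyclised dimer diacetate
Product: 39 Δ6 dimer diacetate
Conditions: DDQ (1.05 equiv), dioxane, 25 °C
Reagents that add atoms: none
Why: Quinone dehydrogenation at benzylic C6 of the electron-rich dialkoxy ring A (as in step 21) should install C6=C7, while the acetylated ring A′ is deactivated towards hydride abstraction at C6′.

Step 27
Reactants: 39 Δ6 dimer diacetate
Product: 40 CNP0344950.1 (target)
Conditions: K2CO3 (cat.), MeOH/THF, 0 °C; AcOH quench
Reagents that add atoms: none
Why: Mild transesterification removes the two aryl acetates; the hindered quaternary methyl esters and the aryl ethers should be inert, and the short cold reaction limits phenoxide-induced opening of the benzylic ether.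

**Compound list**

1 | 6,7-dimethoxy-3,4-dihydronaphthalen-2(1H)-one | COc1cc2CCC(=O)Cc2cc1OC | starting material
2 | 1-(6,7-dimethoxy-3,4-dihydronaphthalen-2-yl)pyrrolidine | COc1cc2CCC(N3CCCC3)=Cc2cc1OC | intermediate
3 | 1-(6,7-dimethoxy-1-methyl-3,4-dihydronaphthalen-2(1H)-ylidene)pyrrolidinium iodide | COc1cc2CCC(=[N+]3CCCC3)C(C)c2cc1OC.[I-] | intermediate
4 | rac-6,7-dimethoxy-1-methyl-3,4-dihydronaphthalen-2(1H)-one | COc1cc2CCC(=O)C(C)c2cc1OC | intermediate
5 | pent-1-en-3-one | C=CC(=O)CC | starting material
6 | 6,7-dimethoxy-1-methyl-N-[(S)-1-phenylethyl]-3,4-dihydronaphthalen-2-amine | COc1cc2CCC(N[C@@H](C)c3ccccc3)=C(C)c2cc1OC | intermediate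
7 | N-[(S)-1-phenylethyl] imine (at the ring carbonyl) of 8 | CCC(=O)CC[C@]1(C)C(=N[C@@H](C)c3ccccc3)CCc2cc(OC)c(OC)cc12 | intermediate
8 | (S)-6,7-dimethoxy-1-methyl-1-(3-oxopentyl)-3,4-dihydronaphthalen-2(1H)-one | CCC(=O)CC[C@]1(C)C(=O)CCc2cc(OC)c(OC)cc12 | intermediate
9 | 6,7-dimethoxy-1,4a-dimethyl-4,4a,9,10-tetrahydrophenanthren-2(3H)-one, 4a-methyl β (rings A–C; C13 ketone, C8=C14, 9β-Me) | CC1=C2CCc3cc(OC)c(OC)cc3[C@]2(C)CCC1=O | intermediate
10 | 4-bromo derivative of 9 (Br on ring A carbon C4) | CC1=C2CCc3c(Br)c(OC)c(OC)cc3[C@]2(C)CCC1=O | intermediate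
11 | 4-methyl derivative of 9 (2,3-dimethoxy-4-methyl ring A) | CC1=C2CCc3c(C)c(OC)c(OC)cc3[C@]2(C)CCC1=O | intermediate
12 | lithium C13–C14 enolate of the 8α-H ketone | [Li]OC1=C(C)[C@H]2CCc3c(C)c(OC)c(OC)cc3[C@]2(C)CC1 | intermediate
13 | 14α-(2-chloroethyl)-14β-methyl-8α-H-9β-methyl C13 ketone | ClCC[C@]1(C)[C@H]2CCc3c(C)c(OC)c(OC)cc3[C@]2(C)CCC1=O | intermediate
14 | Δ11-13-ketone of 13 | ClCC[C@]1(C)[C@H]2CCc3c(C)c(OC)c(OC)cc3[C@]2(C)C=CC1=O | intermediate
15 | 13β-hydroxy-13α-methyl-Δ11 tertiary alcohol | ClCC[C@]1(C)[C@H]2CCc3c(C)c(OC)c(OC)cc3[C@]2(C)C=C[C@@]1(C)O | intermediate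
16 | 11β-hydroxy-13-methyl-Δ12 allylic alcohol | ClCC[C@]1(C)[C@H]2CCc3c(C)c(OC)c(OC)cc3[C@]2(C)[C@@H](O)C=C1C | intermediate
17 | 11β-(3-methylbut-2-enoyloxy) ester of 16 | ClCC[C@]1(C)[C@H]2CCc3c(C)c(OC)c(OC)cc3[C@]2(C)[C@@H](OC(=O)C=C(C)C)C=C1C | intermediate
18 | trimethylsilyl dienol ether (ketene acetal) of 17, isopropenyl cis to OSiMe3 | ClCC[C@]1(C)[C@H]2CCc3c(C)c(OC)c(OC)cc3[C@]2(C)[C@@H](O/C(O[Si](C)(C)C)=C/C(C)=C)C=C1C | intermediate
19 | trimethylsilyl ester of 20 | ClCC[C@]1(C)[C@H]2CCc3c(C)c(OC)c(OC)cc3[C@]2(C)C=C[C@@]1(C)[C@H](C(=O)O[Si](C)(C)C)C(C)=C | intermediate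
20 | Δ11 acid: 13α-methyl, 13β-[C18H(C19O2H)(isopropenyl)] | ClCC[C@]1(C)[C@H]2CCc3c(C)c(OC)c(OC)cc3[C@]2(C)C=C[C@@]1(C)[C@H](C(=O)O)C(C)=C | intermediate
21 | primary alcohol from 20 (C19H2OH) | ClCC[C@]1(C)[C@H]2CCc3c(C)c(OC)c(OC)cc3[C@]2(C)C=C[C@@]1(C)[C@H](CO)C(C)=C | intermediate
22 | aldehyde from 21 (C19HO) | ClCC[C@]1(C)[C@H]2CCc3c(C)c(OC)c(OC)cc3[C@]2(C)C=C[C@@]1(C)[C@H](C=O)C(C)=C | intermediate
23 | methyl (triphenylphosphoranylidene)acetate | COC(=O)C=P(c1ccccc1)(c1ccccc1)c1ccccc1 | starting material
24 | (1-methoxy-1-oxopent-4-en-2-yl)triphenylphosphonium bromide | C=CCC(C(=O)OC)[P+](c1ccccc1)(c1ccccc1)c1ccccc1.[Br-] | intermediate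
25 | methyl 2-(triphenylphosphoranylidene)pent-4-enoate | C=CCC(C(=O)OC)=P(c1ccccc1)(c1ccccc1)c1ccccc1 | intermediate
26 | (E)-enoate: C18 bears isopropenyl and CH=C(allyl)CO2Me | ClCC[C@]1(C)[C@H]2CCc3c(C)c(OC)c(OC)cc3[C@]2(C)C=C[C@@]1(C)[C@H](/C=C(\CC=C)C(=O)OC)C(C)=C | intermediate
27 | ring E cyclohexa-1,4-diene ester (C19=C20–CO2Me, C17(Me)=C22) | ClCC[C@]1(C)[C@H]2CCc3c(C)c(OC)c(OC)cc3[C@]2(C)C=C[C@@]1(C)[C@@H]4C=C(C(=O)OC)CC=C4C | intermediate
28 | lithium ester enolate at C20 | ClCC[C@]1(C)[C@H]2CCc3c(C)c(OC)c(OC)cc3[C@]2(C)C=C[C@@]1(C)[C@@H]4CC(=C(OC)O[Li])CC=C4C | intermediate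
29 | 20β-methyl-20α-methoxycarbonyl ring E compound (C17=C22, C11=C12) | ClCC[C@]1(C)[C@H]2CCc3c(C)c(OC)c(OC)cc3[C@]2(C)C=C[C@@]1(C)[C@@H]4C[C@](C)(C(=O)OC)CC=C4C | intermediate
30 | 11,12-dihydro derivative of 29 | ClCC[C@]1(C)[C@H]2CCc3c(C)c(OC)c(OC)cc3[C@]2(C)CC[C@@]1(C)[C@@H]4C[C@](C)(C(=O)OC)CC=C4C | intermediate
31 | seco-D monomer iodide (14α-CH2CH2I, 2,3-dimethoxy) | ICC[C@]1(C)[C@H]2CCc3c(C)c(OC)c(OC)cc3[C@]2(C)CC[C@@]1(C)[C@@H]4C[C@](C)(C(=O)OC)CC=C4C | intermediate
32 | seco-D catechol (2,3-dihydroxy) | ICC[C@]1(C)[C@H]2CCc3c(C)c(O)c(O)cc3[C@]2(C)CC[C@@]1(C)[C@@H]4C[C@](C)(C(=O)OC)CC=C4C | intermediate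
33 | Δ6 seco-D styrene, 2,3-dimethoxy | ICC[C@]1(C)[C@H]2C=Cc3c(C)c(OC)c(OC)cc3[C@]2(C)CC[C@@]1(C)[C@@H]4C[C@](C)(C(=O)OC)CC=C4C | intermediate
34 | Δ6 seco-D vinylcatechol | ICC[C@]1(C)[C@H]2C=Cc3c(C)c(O)c(O)cc3[C@]2(C)CC[C@@]1(C)[C@@H]4C[C@](C)(C(=O)OC)CC=C4C | intermediate
35 | Δ6 seco-D vinylcatechol diacetate | ICC[C@]1(C)[C@H]2C=Cc3c(C)c(OC(C)=O)c(OC(C)=O)cc3[C@]2(C)CC[C@@]1(C)[C@@H]4C[C@](C)(C(=O)OC)CC=C4C | intermediate
36 | seco-D 2,3-o-quinone | ICC[C@]1(C)[C@H]2CCC3=C(C)C(=O)C(=O)C=C3[C@]2(C)CC[C@@]1(C)[C@@H]4C[C@](C)(C(=O)OC)CC=C4C | intermediate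
37 | bis-seco dimer (6′α,7′α-dioxane; 2′,3′-diacetate; two CH2CH2I arms; two C17=C22 alkenes) | ICC[C@]1(C)[C@H]2CCc3c(cc4c(c3C)O[C@@H]5[C@H](O4)c6c(cc(OC(C)=O)c(OC(C)=O)c6C)[C@]6(C)CC[C@@](C)([C@@H]7C[C@](C)(C(=O)OC)CC=C7C)[C@](C)(CCI)[C@@H]56)[C@]2(C)CC[C@@]1(C)[C@@H]8C[C@](C)(C(=O)OC)CC=C8C | intermediate
38 | bis-cyclised dimer, 2′,3′-diacetate, 6,7-dihydro | COC(=O)[C@]1(C)CC[C@]2(C)CC[C@]3(C)[C@H]4CCc5c(cc6c(c5C)O[C@@H]5[C@H](O6)c6c(cc(OC(C)=O)c(OC(C)=O)c6C)[C@]6(C)CC[C@@]7(C)[C@@H]8C[C@](C)(C(=O)OC)CC[C@]8(C)CC[C@]7(C)[C@@H]56)[C@]4(C)CC[C@@]3(C)[C@@H]2C1 | intermediate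
39 | Δ6 dimer 2′,3′-diacetate | COC(=O)[C@]1(C)CC[C@]2(C)CC[C@]3(C)[C@H]4C=Cc5c(cc6c(c5C)O[C@@H]5[C@H](O6)c6c(cc(OC(C)=O)c(OC(C)=O)c6C)[C@]6(C)CC[C@@]7(C)[C@@H]8C[C@](C)(C(=O)OC)CC[C@]8(C)CC[C@]7(C)[C@@H]56)[C@]4(C)CC[C@@]3(C)[C@@H]2C1 | intermediate
40 | CNP0344950.1 | COC(=O)[C@]1(C)CC[C@]2(C)CC[C@]3(C)[C@H]4C=Cc5c(cc6c(c5C)O[C@@H]5[C@H](O6)c6c(cc(O)c(O)c6C)[C@]6(C)CC[C@@]7(C)[C@@H]8C[C@](C)(C(=O)OC)CC[C@]8(C)CC[C@]7(C)[C@@H]56)[C@]4(C)CC[C@@]3(C)[C@@H]2C1 | target

**Count**

Total step count: 27. Longest linear sequence: 25 steps (1–13, 15–19, 21–27).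

**Steps most likely to fail**

1. Step 25 (Proposed new method). The tertiary C17 radical may be reduced before nickel captures it, the iodide may be reduced, or only one of the two rings may close. The fallback uses known chemistry and runs from 37 directly to 38: a reductive radical cyclisation with Bu3SnH and AIBN (syringe-pump addition, PhH, 80 °C). Here the polarity is reversed: the primary C16 radical from each iodide adds 6-exo to C17 of the ring E alkene, and the resulting C22 radical is reduced by the stannane. The 7-endo alternative would bridge ring E, which should favour the 6-exo mode, and the cis D/E fusion is again enforced by the tether. No new compound is formed on the way.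

2. Step 24. The o-quinone may tautomerise to its quinone methide before it reacts, or the thermal cycloaddition may show poor regio- or facial selectivity. The fallback runs from 32 and 35 to 37: quinone 36 is generated as before and united with 35 by the photochemical [4+2] addition of a triplet o-quinone to an alkene (visible light, CH2Cl2, −40 °C). This is a stepwise biradical process that passes through the benzylic C6′ radical, does not depend on the frontier-orbital match of the thermal reaction, and runs below the temperature at which the quinone isomerises. No new compound is formed on the way.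

3. Step 26. Over-oxidation may occur by hydride loss from the allylic C8–H of the new styrene (with methyl migration), or DDQ may attack the benzylic C6′–H of the lower half. The fallback runs from 38 to 39: radical benzylic bromination at C6 of the upper half (NBS, AIBN, PhCF3, 80 °C) to the 6-bromo derivative of 38 F1, followed by E2 elimination towards C7 with DBU (toluene, 60 °C).

**Further compounds**

F0 | step 25 | none | none
F0 | step 24 | none | none
F1 | step 26 | 6-bromo derivative of 38 (configuration at C6 not controlled) | COC(=O)[C@]1(C)CC[C@]2(C)CC[C@]3(C)[C@H]4CC(Br)c5c(cc6c(c5C)O[C@@H]5[C@H](O6)c6c(cc(OC(C)=O)c(OC(C)=O)c6C)[C@]6(C)CC[C@@]7(C)[C@@H]8C[C@](C)(C(=O)OC)CC[C@]8(C)CC[C@]7(C)[C@@H]56)[C@]4(C)CC[C@@]3(C)[C@@H]2C1
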